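The data come from a simulation on assumed constants; noise was put on by code.

Follow the uptake.

| flask | left-handed substrate | right-handed substrate | partner | remark | time |
|---|---|---|---|---|---|
| ochre | 0.050 M | 0.050 M | 1.1 equiv (in portions, 4) | the very flask that is asked about, followed so far; portions every 5.0 h |  |
| green | 0.10 M | 0.10 M | 1.1 equiv (in portions, 4) | run made earlier; portions every 5.0 h |  |
| flask | 0.050 M | 0.050 M | 1.10 equiv (in portions, 4) | the portions of partner follow each other after 5.0 h, the first at the start | 8.0 d |

| run | time / d | left-handed substrate / % | left-handed product / % |
|---|---|---|---|
| ochre | 0.250 | 48 | 1 |
| ochre | 0.500 | 41 | 11 |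
| ochre | 0.833 | 32 | 19 |
| ochre | 1.67 | 24 | 27 |
| ochre | 3.00 | 18 | 28 |
| green | 0.625 | 34 | 18 |
| green | 1.25 | 21 | 33 |
| green | 2.50 | 11 | 32 |
| green | 4.00 | 16 | 36 |
| green | 8.00 | 15 | 33 |

(standard deviation of a reading: 2 percentage points)

- at 8.0 d, what has stopped the reaction, if anything has (the partner has run out first / all of the left-handed substrate has reacted / it is still moving)
- conversion of left-handed substrate and right-handed substrate together at 8.0 d
- amount of left-handed product at 8.0 d, in percent of the left-handed substrate and right-handed substrate together charged
- amount of right-handed substrate at 8.0 d, in percent of the left-handed substrate and right-handed substrate together charged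

- partner is single-handed; left-handed substrate and right-handed substrate are mirror images of each other, charged as a racemate, each of them at the stated concentration
- the numbers in the tables scatter with a standard deviation of 2 percentage points
- the reaction counts as stopped when no species that holds the left-handed substrate and right-handed substrate together changes by six tenths of a point or more over the second half of the time
- the handed part of partner does not stay in what it makes, so the products of the two hands are mirror images too

In the ochre flask the last portion goes in at 0.625 d, so later readings show decay without dosing. Let the uptake be the mean of the fall in left-handed substrate and the rise in left-handed product. It is 8 percentage points from 0.833 d to 1.67 d, then 3.5 points up to 3.00 d. Per day, that is a drop by a factor of 3.63, while left-handed substrate falls by a factor of 1.78, less, so the partner is fading too: it is the limiting reagent.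

These readings, with their scatter, give τ = 0.840 d, the uptake lifetime, the time in which the daily uptake shrinks by the factor e. Against it stands the second half of the flask, 4.00 d, or 4.76 lifetimes. Extrapolated, the ochre flask gains 1 point after 3.00 d, reaching 31.0 % left-handed product. Its second half gains 0.3 points, under the margin, so this reckoning calls it stopped, with the partner out. No reading shows right-handed substrate, so it gets no number here.

The forecast gave it is still moving ("The flask is nearly finished but formally still moving"), with conversion 54 %, left-handed product 34.5 % and right-handed substrate 30.5 %.

The flask gives: the partner has run out first, conversion 37.6 %, left-handed product 31.2 %, right-handed substrate 43.5 %.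

    partner → decomposed reagent (k = 4.60 × 10⁻⁶ /s)
    partner + right-handed substrate → right-handed product (k = 3.70 × 10⁻⁵ /M/s)
    partner → decomposition product (k = 1.50 × 10⁻⁸ /s)
    partner + left-handed substrate → left-handed product (k = 2.60 × 10⁻⁴ /M/s)

At 8.00 d the ochre flask holds 0.0388 % of its partner, down from 1.83 % at 4.00 d. In the neighbour flask with 0.280 equiv of partner, the span from the last portion to the asked time is 8.78 times τ, but τ was read in the ochre flask at 1.1 equiv, so this count is a rough yardstick and not a lifetime of that neighbour. That neighbour holds 0 % of its partner at 8.00 d, with left-handed substrate at 40.9 % and left-handed product at 9.05 %.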